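The synthesis rests on disconnecting the spiro γ-lactone at its C11–C12 bond. The feature exploited is the ketal carbon C11, shared by the tetrahydrofuran and lactone rings: in the lactol-ester precursor its C11–H is a doubly oxygen-activated hydrogen held 1,6 to the oxygen of a pendant aldehyde (C12). A Norrish–Yang photocyclisation moves that hydrogen to the aldehyde oxygen and collapses the resulting C11/C12 biradical, so one operation closes the spiro lactone and creates the C11 ketal and the C12 carbinol. The precursor is the anomeric 2-formylpropanoate of an N-Boc azepane-fused lactol, built by a butenolide Michael addition–ethylation; the enaminone ring with its 9a-hydroxyl is added last.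

Key step: step 10

Remarks: Skeleton atoms carry stemoninine-type labels: N4, C5–C7, C8 (O-bearing CH), C9, C9a, C1 (C=O), C2, C3 in the azepane/pyrrolinone part; C10 (ethyl-bearing), C11 (spiro), C12 (carbinol), C13, C14 (lactone C=O); C18–C21 for the pendant lactone. Assumption: C9a is formed unselectively in step 4 and carried as an epimer pair (no stereo mark in the SMILES of 9–14, 16–23 and 32–34), because it becomes trigonal before it is fixed in step 19. C13 of 16–18 comes from a racemic acid and is set in step 10.

**Route**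

Step 1
Reactants: 1 4-chlorobutanal; 2 methyl propiolate
Product: 3 methyl (R)-7-chloro-4-hydroxyhept-2-ynoate
Conditions: Me2Zn (3 equiv), ProPhenol (10 mol%, antipode giving the R alcohol), Ph3P=O (20 mol%), PhMe, 0 °C
Reagents that add atoms: none
Why: Zinc–ProPhenol catalysed asymmetric alkynylation of an aliphatic aldehyde with methyl propiolate, in which the chiral dinuclear zinc catalyst selects the aldehyde face and so sets C8 (R).

Step 2
Reactants: 3 methyl (R)-7-chloro-4-hydroxyhept-2-ynoate
Product: 5 (R)-5-(3-chloropropyl)furan-2(5H)-one, via Z-hydroxy-enoate 4 (not isolated)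
Conditions: H2 (1 atm), Lindlar catalyst, quinoline, EtOAc, rt; then PPTS (cat.), PhMe, 60 °C
Reagents that add atoms: none
Why: Lindlar semihydrogenation should give the Z-γ-hydroxy enoate, which lactonises by acid-catalysed transesterification to the butenolide without touching C8 or the alkyl chloride.

Step 3
Reactants: 6 dibenzylamine; 7 tert-butyl bromoacetate
Product: 8 tert-butyl N,N-dibenzylglycinate
Conditions: K2CO3, MeCN, rt
Reagents that add atoms: none
Why: SN2 N-alkylation of a secondary amine by an α-bromo ester.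

Step 4
Reactants: 8 tert-butyl N,N-dibenzylglycinate; 5 (R)-5-(3-chloropropyl)furan-2(5H)-one
Product: 10 tert-butyl 2-(dibenzylamino)-2-[(2R,3R,4S)-2-(3-chloropropyl)-4-ethyl-5-oxooxolan-3-yl]acetate (C9a epimers), via lithium lactone enolate 9 (not isolated)
Conditions: LDA, THF, −78 °C; then 5, −78 °C; then EtI, DMPU, −78 → −30 °C
Reagents that add atoms: iodoethane (CCI)
Why: Tandem Michael addition–enolate alkylation (three-component coupling on a butenolide), in which the ester enolate adds 1,4 anti to the C8 side chain (C9), the resulting lactone enolate is ethylated anti to the new C9 substituent (C10, giving the 8,9-trans-9,10-trans lactone), and C9a forms as an inconsequential epimer pair.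

Step 5
Reactants: 10 dibenzylamino lactone
Product: 12 tert-butyl 2-[(tert-butoxycarbonyl)amino]-2-[(2R,3R,4S)-2-(3-chloropropyl)-4-ethyl-5-oxooxolan-3-yl]acetate (C9a epimers), via primary amine 11 (not isolated)
Conditions: H2 (1 atm), Pd(OH)2/C, Boc2O, EtOAc–EtOH, rt
Reagents that add atoms: di-tert-butyl dicarbonate (CC(C)(C)OC(=O)OC(=O)OC(C)(C)C)
Why: Hydrogenolysis of both N-benzyl groups with in situ Boc capture of the primary amine, which forestalls O→N acyl shift onto the lactone while the alkyl chloride survives neutral Pd/H2.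

Step 6
Reactants: 12 NH-Boc chloro lactone
Product: 13 di-tert-butyl (3S,3aR,8aR)-3-ethyl-2-oxoperhydrofuro[3,2-c]azepine-4,5-dicarboxylate (8,9-trans, 9,10-trans; C9a epimers)
Conditions: NaH (1.05 equiv), NaI (cat.), DMF, 0 °C → rt
Reagents that add atoms: none
Why: Intramolecular N-alkylation of the carbamate anion (7-exo-tet, through the iodide formed by Finkelstein exchange) should close the azepane ring without creating a stereocentre.

Step 7
Reactants: 13 N-Boc azepane-fused lactone
Product: 14 lactol of 13 (C11 hemiacetal, anomers; C9a epimers)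
Conditions: DIBAL-H (1.2 equiv), CH2Cl2, −78 °C; Rochelle salt
Reagents that add atoms: none
Why: DIBAL half-reduction of the γ-lactone to the lactol at −78 °C, where the hindered tert-butyl ester and the carbamate are inert.

Step 8
Reactants: 14 lactol; 15 2-methylbut-3-enoic acid (racemic)
Product: 16 anomeric 2-methylbut-3-enoate of 14, acyloxy group trans to the C10 ethyl (11R; C13 and C9a epimers)
Conditions: DCC, DMAP (cat.), CH2Cl2, −20 → 0 °C
Reagents that add atoms: none
Why: Steglich esterification of the equilibrating lactol, which should acylate the anomeric hydroxyl mainly trans to the C10 ethyl group (less hindered face) and so leave the C11–H cis to ethyl.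

Step 9
Reactants: 16 anomeric butenoate
Product: 18 anomeric 2-methyl-3-oxopropanoate (2-formylpropanoate) of 14 (11R; C13 labile, C9a epimers), via secondary ozonide 17 (not isolated)
Conditions: O3, CH2Cl2, −78 °C; then PPh3, −78 °C → rt
Reagents that add atoms: ozone ([O-][O+]=O)
Why: Ozonolysis of the only alkene with reductive work-up gives the β-formyl ester under neutral conditions that spare the acylal, the carbamate and the tert-butyl ester.

Step 10
Reactants: 18 anomeric 2-formylpropanoate
Product: 20 spiro β-hydroxy-γ-lactone (8R,9R,10S,11S,12R,13R; N-Boc, tert-butyl ester; C9a epimers), via 1,5-biradical 19 (not isolated)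
Conditions: hν (300–310 nm, Pyrex), degassed C6H6 (5 mM), 20 °C
Reagents that add atoms: none
Why: Proposed new method: n→π* excitation of the aldehyde is followed by 1,6-hydrogen transfer (δ-abstraction through a seven-membered transition state) of the anomeric C11–H to the C12 oxygen, and the 1,5-biradical 19 (dioxy-stabilised C11 radical, hydroxyalkyl C12 radical) recombines to forge C11–C12. The closest known reaction types are the Norrish–Yang photocyclisation of β-oxo esters to β-hydroxy-γ-lactones by δ-hydrogen abstraction from the ester alkoxy group and the photocyclisation of 3-oxoalkyl glycosides to anomeric spiroketals; an aldehyde chromophore acting on an acylal C–H is new. The only ring closed is the five-membered lactone, by radical–radical combination (Yang cyclisation) within the O–C(=O)–C–C tether held in its s-trans ester rotamer. C11 should form with retention (C12 bonds on the face vacated by hydrogen while the acyloxy oxygen stays trans to the C10 ethyl), the C12 hydroxyl should turn toward the tetrahydrofuran oxygen and away from C10, and C13, which equilibrates in 18 through the enol, should react as the epimer that puts methyl anti to that hydroxyl. The step needs δ-abstraction to win over Norrish type I cleavage and over other hydrogen transfers; this is secured by C11–H being the only doubly oxygen-activated hydrogen within reach, by the nitrogen being a non-quenching carbamate and by dilute, degassed conditions.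

Step 11
Reactants: 20 spiro hydroxy lactone
Product: 22 N-Boc amino acid (C9a carboxylic acid; C9a epimers), via amino acid 21 (not isolated)
Conditions: TFA–CH2Cl2 (1:3), 0 °C → rt; evaporate; then Boc2O, i-Pr2NEt, MeCN, rt
Reagents that add atoms: di-tert-butyl dicarbonate (CC(C)(C)OC(=O)OC(=O)OC(C)(C)C)
Why: Acidolysis removes both tert-butyl groups (ester and carbamate) and the liberated secondary amine is re-protected by carbamoylation, the spiro acylal and the secondary alcohol being stable to anhydrous acid and to Boc2O without DMAP.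

Step 12
Reactants: 22 N-Boc amino acid
Product: 23 S-ethyl thioester of 22 (C9a epimers)
Conditions: EtSH (3 equiv), EDC·HCl, DMAP (cat.), CH2Cl2, 0 °C
Reagents that add atoms: ethanethiol (CCS)
Why: Steglich-type thioesterification, in which the thiol should outcompete the hindered secondary C12 hydroxyl for the activated acid.

Step 13
Reactants: 24 (S)-2-methylsuccinic acid
Product: 25 (S)-2-methylsuccinic anhydride
Conditions: AcCl, reflux
Reagents that add atoms: none
Why: Cyclodehydration of the 1,4-diacid to the anhydride with acetyl chloride, which leaves the C20 stereocentre untouched.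

Step 14
Reactants: 25 (S)-2-methylsuccinic anhydride; 26 bis(trimethylsilyl)acetylene
Product: 27 (S)-2-methyl-4-oxo-6-(trimethylsilyl)hex-5-ynoic acid
Conditions: AlCl3, CH2Cl2, 0 °C; aq. HCl
Reagents that add atoms: none
Why: Friedel–Crafts-type acylative ipso-desilylation of the alkynylsilane, with the anhydride opening at its less hindered carbonyl (remote from methyl) so that the stereocentre ends α to the free acid.

Step 15
Reactants: 27 ynone acid
Product: 29 methyl (2S,4S)-4-hydroxy-2-methyl-6-(trimethylsilyl)hex-5-ynoate, via keto ester 28 (not isolated)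
Conditions: TMSCHN2, PhMe–MeOH, 0 °C; then RuCl[(S,S)-TsDPEN](p-cymene) (1 mol%), i-PrOH, rt
Reagents that add atoms: (trimethylsilyl)diazomethane (C[Si](C)(C)C=[N+]=[N-])
Why: Esterification followed by Noyori asymmetric transfer hydrogenation of the ynone, in which the (S,S)-catalyst should deliver hydride to one carbonyl face and set C18 (S) irrespective of the remote C20 centre.

Step 16
Reactants: 29 silylated hydroxy ester
Product: 31 (3S,5S)-5-ethynyl-3-methyloxolan-2-one (cis), via desilylated hydroxy-ester 30 (not isolated)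
Conditions: K2CO3, MeOH, 0 °C; then TsOH (cat.), CH2Cl2, rt
Reagents that add atoms: none
Why: Base-mediated protodesilylation of the alkynylsilane and acid-catalysed lactonisation of the γ-hydroxy ester should give the cis lactone with both stereocentres unchanged.

Step 17
Reactants: 23 S-ethyl thioester; 31 (3S,5S)-5-ethynyl-3-methyloxolan-2-one
Product: 32 ynone (C9a–C(=O)–C≡C–C18; C9a epimers)
Conditions: PdCl2(dppf) (10 mol%), P(2-furyl)3 (25 mol%), CuI (1.7 equiv), Et3N, DMF, rt → 40 °C
Reagents that add atoms: none
Why: Fukuyama-type Pd/Cu coupling of a thiol ester with a terminal alkyne gives the ynone chemoselectively at the thioester, leaving both lactones, the carbamate and the free hydroxyl untouched.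

Step 18
Reactants: 32 ynone
Product: 34 9a-H pyrrolinone (9a-deoxy target; C9a epimers), via amino ynone 33 (not isolated)
Conditions: TFA–CH2Cl2 (1:4), 0 °C; then sat. aq. NaHCO3, CH2Cl2, rt (Ar)
Reagents that add atoms: none
Why: Boc removal frees the azepane nitrogen, which should add to the ynone in a 5-endo-dig aza-Michael cyclisation to the vinylogous amide (1,2-dihydro-3H-pyrrol-3-one), C9a remaining a labile epimer pair.

Step 19
Reactants: 34 9a-H pyrrolinone
Product: 36 CNP0182700.1 (target), via 9a-hydroperoxide 35 (not isolated)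
Conditions: O2 (1 atm), Et3N (cat.), CH2Cl2, rt; then Me2S
Reagents that add atoms: dioxygen (O=O)
Why: Autoxidation of the 2-H pyrrol-3(2H)-one through its 3-hydroxypyrrole tautomer and the captodative C9a radical, with oxygen expected to enter on the face syn to H9 and anti to the C10 branch to give the 9aS hydroperoxide, which dimethyl sulfide reduces to the hemiaminal.

**Compound list**

1 | 4-chlorobutanal | ClCCCC=O | starting material
2 | methyl propiolate | C#CC(=O)OC | starting material
3 | methyl (R)-7-chloro-4-hydroxyhept-2-ynoate | COC(=O)C#C[C@H](O)CCCCl | intermediate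
4 | methyl (R,Z)-7-chloro-4-hydroxyhept-2-enoate | COC(=O)/C=C\[C@H](O)CCCCl | intermediate
5 | (R)-5-(3-chloropropyl)furan-2(5H)-one | O=C1C=C[C@@H](CCCCl)O1 | intermediate
6 | dibenzylamine | C(NCc1ccccc1)c1ccccc1 | starting material
7 | tert-butyl bromoacetate | CC(C)(C)OC(=O)CBr | starting material
8 | tert-butyl N,N-dibenzylglycinate | CC(C)(C)OC(=O)CN(Cc1ccccc1)Cc1ccccc1 | intermediate
9 | lithium lactone enolate of the Michael adduct (C9a epimers) | [Li+].[O-]C1=C[C@H](C(N(Cc2ccccc2)Cc2ccccc2)C(=O)OC(C)(C)C)[C@@H](CCCCl)O1 | intermediate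
10 | tert-butyl 2-(dibenzylamino)-2-[(2R,3R,4S)-2-(3-chloropropyl)-4-ethyl-5-oxooxolan-3-yl]acetate (C9a epimers) | CC[C@H]1[C@H](C(N(Cc2ccccc2)Cc2ccccc2)C(=O)OC(C)(C)C)[C@@H](CCCCl)OC1=O | intermediate
11 | tert-butyl 2-amino-2-[(2R,3R,4S)-2-(3-chloropropyl)-4-ethyl-5-oxooxolan-3-yl]acetate (C9a epimers) | CC[C@H]1[C@H](C(N)C(=O)OC(C)(C)C)[C@@H](CCCCl)OC1=O | intermediate
12 | tert-butyl 2-[(tert-butoxycarbonyl)amino]-2-[(2R,3R,4S)-2-(3-chloropropyl)-4-ethyl-5-oxooxolan-3-yl]acetate (C9a epimers) | CC[C@H]1[C@H](C(NC(=O)OC(C)(C)C)C(=O)OC(C)(C)C)[C@@H](CCCCl)OC1=O | intermediate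
13 | di-tert-butyl (3S,3aR,8aR)-3-ethyl-2-oxoperhydrofuro[3,2-c]azepine-4,5-dicarboxylate (C9a epimers) | CC[C@H]1[C@H]2[C@@H](CCCN(C(=O)OC(C)(C)C)C2C(=O)OC(C)(C)C)OC1=O | intermediate
14 | lactol of 13 (2-hydroxy in place of 2-oxo; anomers, C9a epimers) | CC[C@H]1[C@H]2[C@@H](CCCN(C(=O)OC(C)(C)C)C2C(=O)OC(C)(C)C)OC1O | intermediate
15 | 2-methylbut-3-enoic acid (racemic) | C=CC(C)C(=O)O | starting material
16 | anomeric 2-methylbut-3-enoate of 14, acyloxy trans to the C10 ethyl (11R; C13 and C9a epimers) | CC[C@H]1[C@H]2[C@@H](CCCN(C(=O)OC(C)(C)C)C2C(=O)OC(C)(C)C)O[C@@H]1OC(=O)C(C)C=C | intermediate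
17 | secondary ozonide (1,2,4-trioxolane) of 16 | CC[C@H]1[C@H]2[C@@H](CCCN(C(=O)OC(C)(C)C)C2C(=O)OC(C)(C)C)O[C@@H]1OC(=O)C(C)C1OCOO1 | intermediate
18 | anomeric 2-methyl-3-oxopropanoate of 14 (11R; C13 labile, C9a epimers) | CC[C@H]1[C@H]2[C@@H](CCCN(C(=O)OC(C)(C)C)C2C(=O)OC(C)(C)C)O[C@@H]1OC(=O)C(C)C=O | intermediate
19 | C11/C12 1,5-biradical from 18 | CC[C@H]1[C@H]2[C@@H](CCCN(C(=O)OC(C)(C)C)C2C(=O)OC(C)(C)C)O[C]1OC(=O)C(C)[CH]O | intermediate
20 | spiro β-hydroxy-γ-lactone, N-Boc, tert-butyl ester (8R,9R,10S,11S,12R,13R; C9a epimers) | CC[C@H]1[C@H]2[C@@H](CCCN(C(=O)OC(C)(C)C)C2C(=O)OC(C)(C)C)O[C@]12OC(=O)[C@H](C)[C@H]2O | intermediate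
21 | amino acid from 20 (handled as its trifluoroacetate salt) | CC[C@H]1[C@H]2[C@@H](CCCNC2C(=O)O)O[C@]12OC(=O)[C@H](C)[C@H]2O | intermediate
22 | N-Boc amino acid (C9a epimers) | CC[C@H]1[C@H]2[C@@H](CCCN(C(=O)OC(C)(C)C)C2C(=O)O)O[C@]12OC(=O)[C@H](C)[C@H]2O | intermediate
23 | S-ethyl thioester of 22 (C9a epimers) | CC[C@H]1[C@H]2[C@@H](CCCN(C(=O)OC(C)(C)C)C2C(=O)SCC)O[C@]12OC(=O)[C@H](C)[C@H]2O | intermediate
24 | (S)-2-methylsuccinic acid | OC(=O)C[C@H](C)C(=O)O | starting material
25 | (S)-2-methylsuccinic anhydride | O=C1C[C@H](C)C(=O)O1 | intermediate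
26 | bis(trimethylsilyl)acetylene | C[Si](C)(C)C#C[Si](C)(C)C | starting material
27 | (S)-2-methyl-4-oxo-6-(trimethylsilyl)hex-5-ynoic acid | C[Si](C)(C)C#CC(=O)C[C@H](C)C(=O)O | intermediate
28 | methyl (S)-2-methyl-4-oxo-6-(trimethylsilyl)hex-5-ynoate | C[Si](C)(C)C#CC(=O)C[C@H](C)C(=O)OC | intermediate
29 | methyl (2S,4S)-4-hydroxy-2-methyl-6-(trimethylsilyl)hex-5-ynoate | C[Si](C)(C)C#C[C@@H](O)C[C@H](C)C(=O)OC | intermediate
30 | methyl (2S,4S)-4-hydroxy-2-methylhex-5-ynoate | C#C[C@@H](O)C[C@H](C)C(=O)OC | intermediate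
31 | (3S,5S)-5-ethynyl-3-methyloxolan-2-one | C#C[C@@H]1C[C@H](C)C(=O)O1 | intermediate
32 | ynone from 23 and 31 (N-Boc; C9a epimers) | CC[C@H]1[C@H]2[C@@H](CCCN(C(=O)OC(C)(C)C)C2C(=O)C#C[C@@H]3C[C@H](C)C(=O)O3)O[C@]12OC(=O)[C@H](C)[C@H]2O | intermediate
33 | amino ynone (N–H azepane; C9a epimers) | CC[C@H]1[C@H]2[C@@H](CCCNC2C(=O)C#C[C@@H]3C[C@H](C)C(=O)O3)O[C@]12OC(=O)[C@H](C)[C@H]2O | intermediate
34 | 9a-H pyrrolinone (9a-deoxy target; C9a epimers) | CC[C@H]1[C@H]2[C@@H](CCCN3C([C@@H]4C[C@H](C)C(=O)O4)=CC(=O)C23)O[C@]12OC(=O)[C@H](C)[C@H]2O | intermediate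
35 | 9a-hydroperoxide (9aS) | CC[C@H]1[C@H]2[C@@H](CCCN3C([C@@H]4C[C@H](C)C(=O)O4)=CC(=O)[C@@]23OO)O[C@]12OC(=O)[C@H](C)[C@H]2O | intermediate
36 | CNP0182700.1 (8R,9S,9aS,10S,11S,12R,13R,18S,20S) | CC[C@H]1[C@H]2[C@@H](CCCN3C([C@@H]4C[C@H](C)C(=O)O4)=CC(=O)[C@@]23O)O[C@]12OC(=O)[C@H](C)[C@H]2O | target

**Step count**

Total: 19 steps. Longest linear sequence: 14 steps (1, 2, 4–12, 17–19).

**Three steps most likely to fail**

Step 10 (Proposed new method). Norrish type I cleavage and decarbonylation of the excited α-branched aldehyde may outrun δ-hydrogen abstraction, because the transfer needs the sparsely populated s-trans ester rotamer. The biradical may also collapse with the wrong sense at C11 or C12, or leave C13 as a mixture.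

Step 6. Seven-membered ring closure by the hindered carbamate anion may be slow, so that C-alkylation by the lactone enolate (a bridged ring) or elimination of HCl takes over. The fallback sets out from 10 and returns at 13. Kornblum oxidation of the chloride (NaI, NaHCO3, DMSO, 100 °C) would give the aldehyde F1. Hydrogenolysis (H2, Pd(OH)2/C, AcOH, MeOH) would remove both benzyl groups, and the amino aldehyde would close by intramolecular reductive amination to the N–H azepane F2. Boc2O/Et3N would convert F2 into 13.

Step 19. Oxygen capture at the planar C9a radical may show poor facial selectivity, or the radical chain may over-oxidise the electron-rich enaminone at C2. The fallback sets out from 34 and returns at 36. Double silylation (TMSOTf, Et3N, CH2Cl2, −78 °C) would give the 1-silyloxypyrrole bis-silyl ether F3. Rubottom oxidation with dimethyldioxirane (acetone, −78 °C) would deliver oxygen to C9a of the silyl enol ether anti to the C10 branch, giving the 9a,12-bis(trimethylsilyl) ether F4. Citric acid in aqueous THF would remove both silyl groups to give 36.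

Further compounds
F1 | step 6 | aldehyde from chloride 10 | CC[C@H]1[C@H](C(N(Cc2ccccc2)Cc2ccccc2)C(=O)OC(C)(C)C)[C@@H](CCC=O)OC1=O
F2 | step 6 | N–H azepane-fused lactone tert-butyl ester | CC[C@H]1[C@H]2[C@@H](CCCNC2C(=O)OC(C)(C)C)OC1=O
F3 | step 19 | 1-(trimethylsilyloxy)pyrrole 12-O-trimethylsilyl ether | CC[C@H]1[C@H]2[C@@H](CCCn3c([C@@H]4C[C@H](C)C(=O)O4)cc(O[Si](C)(C)C)c23)O[C@]12OC(=O)[C@H](C)[C@H]2O[Si](C)(C)C
F4 | step 19 | 9a,12-bis(trimethylsilyl) ether of 36 | CC[C@H]1[C@H]2[C@@H](CCCN3C([C@@H]4C[C@H](C)C(=O)O4)=CC(=O)[C@@]23O[Si](C)(C)C)O[C@]12OC(=O)[C@H](C)[C@H]2O[Si](C)(C)C
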